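**Plan**

- Retrosynthesis: after removal of one benzoate, the benzyl ethers and two bromine caps, ring C of unit 2 (the epiafzelechin unit) is cut at C2–C3 and at C4–C4a. This leaves a methyl aryl acetal (unit 1, ring A of unit 2 and the aldehyde carbon that carries ring B) and an E-enol benzoate on C8 of unit 3 of the lower dimer.
- Enabling feature: unit 1 sits on C6 of unit 2, para to O1, so the two ring-A carbons ortho to O1 are the same and no C6/C8 choice arises. C4 of unit 2 is bonded to the 5,7,8a-trioxygenated ring A of unit 3, which stabilises a cation at C4. Ring B of unit 2 is a plain 4-hydroxyphenyl group that can come from a benzaldehyde.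
- The bonds C4(unit 1)–C6(unit 2) and C4(unit 3)–C6(unit 4) are cut next, back to one 8-bromo C4-alkoxy epicatechin building block, phloroglucinol and an 8-bromo epicatechin nucleophile.
- Forward: epicatechin is turned into the bromo building blocks. The upper half arises by capture with phloroglucinol, unmasking of the para phenol and acetal formation. The lower half arises by alkynylation, C4→C6 flavanylation, one-pot hydroboration and fluoride exchange at boron, and copper-catalysed benzoyloxylation. Annulation then closes ring C of unit 2, followed by benzoate removal and hydrogenolysis.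
- Stereochemistry: C2 and C3 of units 1, 3 and 4 come from (−)-epicatechin. C4 of units 1 and 3 is set by attack anti to the 3-benzyloxy group. C2, C3 and C4 of unit 2 are set in the annulation (E-alkene, benzoate-endo approach, chiral phosphate counter-anion).

Key step: step 17

Assumption: the enantiomer of 3,3'-bis(2,4,6-triisopropylphenyl)-1,1'-binaphthyl-2,2'-diyl hydrogen phosphate (TRIP acid) is taken as the one whose anion matches the facial bias of the two fragments; it is chosen by trial.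

Descriptors 4β and 3α follow flavan-3-ol usage: 4β means trans to the 3-oxygen of an epicatechin unit.

**Route**

Step 1
Reactants: 1 (−)-epicatechin
Product: 2 5,7,3',4'-tetra-O-benzylepicatechin
Conditions: BnBr (4.4 equiv), K2CO3, DMF, 0 °C to rt
Reagents that add atoms: benzyl bromide BrCc1ccccc1
Why: Williamson etherification should take the four acidic phenols and leave the secondary 3-OH, with no stereocentre touched.

Step 2
Reactants: 2 5,7,3',4'-tetra-O-benzylepicatechin
Product: 3 8-bromo-5,7,3',4'-tetra-O-benzylepicatechin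
Conditions: NBS (1.0 equiv), CH2Cl2, −78 °C to rt
Reagents that add atoms: N-bromosuccinimide O=C1CCC(=O)N1Br
Why: Electrophilic aromatic bromination of the benzylated flavan-3-ol is expected at C8, the more accessible of the two ring-A positions.

Step 3
Reactants: 3 8-bromo-5,7,3',4'-tetra-O-benzylepicatechin
Product: 4 8-bromo-3,5,7,3',4'-penta-O-benzylepicatechin
Conditions: NaH, BnBr, Bu4NI (cat.), DMF, 0 °C to rt
Reagents that add atoms: benzyl bromide BrCc1ccccc1
Why: Williamson etherification of the 3-OH should proceed without epimerisation because no phenol is free to open ring C.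

Step 4
Reactants: 4 8-bromo-3,5,7,3',4'-penta-O-benzylepicatechin
Product: 5 8-bromo-3,5,7,3',4'-penta-O-benzyl-4β-(2-ethoxyethoxy)epicatechin
Conditions: DDQ (2 equiv), 2-ethoxyethanol (5 equiv), CH2Cl2, rt
Reagents that add atoms: 2-ethoxyethanol CCOCCO
Why: Benzylic oxidation by hydride abstraction at C4 gives the ring-A-stabilised cation, and the alcohol should add anti to the 3-benzyloxy group to set the 4β ether.

Step 5
Reactants: 5 8-bromo-3,5,7,3',4'-penta-O-benzyl-4β-(2-ethoxyethoxy)epicatechin; 6 phloroglucinol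
Product: 7 2-(8-bromo-3,5,7,3',4'-penta-O-benzylepicatechin-4β-yl)benzene-1,3,5-triol
Conditions: 6 (10 equiv), BF3·OEt2 (0.5 equiv), THF–CH2Cl2, −20 to 0 °C
Reagents that add atoms: none
Why: Friedel–Crafts flavanylation of the symmetric triphenol can give only one constitution, the bromine cap prevents self-condensation at C8, and attack anti to the 3-benzyloxy group sets C4 as 4β.

Step 6
Reactants: 7 2-(8-bromo-3,5,7,3',4'-penta-O-benzylepicatechin-4β-yl)benzene-1,3,5-triol
Product: 8 the 5-O-triisopropylsilyl ether of 7 (silyl on the phenol para to the flavanyl group)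
Conditions: TIPSCl (1.05 equiv), imidazole, DMF, −20 to 0 °C
Reagents that add atoms: triisopropylsilyl chloride CC(C)[Si](Cl)(C(C)C)C(C)C
Why: Silylation with a bulky chloride should select the para phenol, since the two ortho phenols are shielded by the flavan-4-yl group.

Step 7
Reactants: 8 the 5-O-triisopropylsilyl ether of 7
Product: 9 the 1,3-di-O-benzyl-5-O-triisopropylsilyl ether of 7
Conditions: BnBr (3 equiv), K2CO3, Bu4NI (cat.), dry DMF, rt
Reagents that add atoms: benzyl bromide BrCc1ccccc1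
Why: Williamson etherification of the two remaining phenols should proceed under anhydrous carbonate conditions that a hindered aryl triisopropylsilyl ether tolerates.

Step 8
Reactants: 9 the 1,3-di-O-benzyl-5-O-triisopropylsilyl ether of 7
Product: 10 3,5-bis(benzyloxy)-4-(8-bromo-3,5,7,3',4'-penta-O-benzylepicatechin-4β-yl)phenol
Conditions: Bu4NF (1.1 equiv), AcOH (1.1 equiv), THF, 0 °C
Reagents that add atoms: none
Why: Fluoride cleaves the aryl silyl ether selectively, and the acetic acid buffer keeps the electron-rich phenol from standing as its phenoxide.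

Step 9
Reactants: 11 4-benzyloxybenzaldehyde
Product: 12 4-benzyloxybenzaldehyde dimethyl acetal
Conditions: HC(OMe)3, p-TsOH (cat.), MeOH, rt
Reagents that add atoms: trimethyl orthoformate COC(OC)OC
Why: Acid-catalysed acetalisation is driven to completion by the orthoformate.

Step 10
Reactants: 12 4-benzyloxybenzaldehyde dimethyl acetal
Product: 13 1-benzyloxy-4-[chloro(methoxy)methyl]benzene (used crude after removal of volatiles)
Conditions: AcCl (1.1 equiv), CH2Cl2, 0 °C to rt, then evaporation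
Reagents that add atoms: acetyl chloride CC(=O)Cl
Why: Exchange of one methoxy group of a benzaldehyde acetal for chloride by an acid chloride is a standard route to α-chloro ethers and is helped here by the para-alkoxy group.

Step 11
Reactants: 10 3,5-bis(benzyloxy)-4-(8-bromo-3,5,7,3',4'-penta-O-benzylepicatechin-4β-yl)phenol; 13 1-benzyloxy-4-[chloro(methoxy)methyl]benzene
Product: 14 methyl aryl acetal of 4-benzyloxybenzaldehyde with phenol 10 (both epimers at the acetal carbon)
Conditions: 13 (1.5 equiv), iPr2NEt, CH2Cl2, −20 °C to rt; chromatography on Et3N-deactivated silica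
Reagents that add atoms: none
Why: O-Alkylation of a phenol by an α-chloro ether under amine base is the usual way to mixed acetals, and the configuration of the acetal carbon is irrelevant because it is ionised in step 17.

Step 12
Reactants: 5 8-bromo-3,5,7,3',4'-penta-O-benzyl-4β-(2-ethoxyethoxy)epicatechin; 15 (triisopropylsilyl)acetylene
Product: 16 3,5,7,3',4'-penta-O-benzyl-4β-(2-ethoxyethoxy)-8-[(triisopropylsilyl)ethynyl]epicatechin
Conditions: 15 (2 equiv), PdCl2(MeCN)2 (5 mol %), XPhos (15 mol %), Cs2CO3, MeCN–THF, 70 °C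
Reagents that add atoms: none
Why: Copper-free Sonogashira coupling with a bulky biarylphosphine is suited to hindered, electron-rich aryl bromides, and the basic medium leaves the C4 ether intact.

Step 13
Reactants: 16 3,5,7,3',4'-penta-O-benzyl-4β-(2-ethoxyethoxy)-8-[(triisopropylsilyl)ethynyl]epicatechin; 4 8-bromo-3,5,7,3',4'-penta-O-benzylepicatechin
Product: 17 perbenzylated lower dimer, 8-[(triisopropylsilyl)ethynyl]epicatechin-(4β→6)-8-bromoepicatechin
Conditions: 4 (3 equiv), TMSOTf (0.3 equiv), CH2Cl2, −78 to −40 °C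
Reagents that add atoms: none
Why: Friedel–Crafts flavanylation can reach only C6 of 4 because C8 carries bromine, the alkynyl group blocks self-condensation of the electrophile, and attack anti to the 3-benzyloxy group sets C4 of unit 3 as 4β.

Step 14
Reactants: 17 perbenzylated lower dimer with the silylalkyne
Product: 18 perbenzylated lower dimer with an ethynyl group on C8 of unit 3
Conditions: Bu4NF (1.2 equiv), THF, 0 °C to rt
Reagents that add atoms: none
Why: Fluoride removes the alkynyl silyl group, and no other group in the molecule is sensitive to it.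

Step 15
Reactants: 18 perbenzylated lower dimer with an ethynyl group on C8 of unit 3
Product: 20 potassium (E)-alkenyltrifluoroborate of the lower dimer, via alkenylboronate 19 (not isolated)
Conditions: pinacolborane (1.2 equiv), Cp2Zr(H)Cl (10 mol %), Et3N (10 mol %), THF, 50 °C; then KHF2 (aq, 4.5 M), MeOH, rt
Reagents that add atoms: pinacolborane CC1(C)OBOC1(C)C; potassium hydrogen difluoride [K+].[F-].F
Why: Zirconium-catalysed hydroboration of the terminal alkyne is a syn addition with boron at the terminal carbon and should give only the E-alkenylboronate 19, and fluoride exchange at boron in the same flask then releases pinacol and gives the trifluoroborate without touching the alkene geometry.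

Step 16
Reactants: 20 potassium (E)-alkenyltrifluoroborate of the lower dimer
Product: 21 (E)-enol benzoate on C8 of unit 3 of the perbenzylated lower dimer
Conditions: benzoic acid (2 equiv), CuBr (20 mol %), DMAP (40 mol %), 4 Å MS, O2 (1 atm), CH2Cl2–MeCN, 40 °C
Reagents that add atoms: benzoic acid OC(=O)c1ccccc1
Why: Copper-catalysed oxidative C–O coupling of alkenyltrifluoroborates with carboxylic acids (Chan–Lam type) forms enol esters with retention of alkene geometry.

Step 17
Reactants: 14 methyl aryl acetal of 4-benzyloxybenzaldehyde with phenol 10; 21 (E)-enol benzoate of the lower dimer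
Product: 24 perbenzylated dibromo tetramer carrying a 3-O-benzoate on unit 2, via aryl oxocarbenium ion 22 (not isolated), via benzylic cation 23 (not isolated)
Conditions: 21 (1.2 equiv), TRIP acid (20 mol %, enantiomer matched to the required configuration of unit 2), 5 Å MS, toluene, −20 °C to rt
Reagents that add atoms: none
Why: Proposed new method: the chiral acid protonates the methoxy group of 14, the sieves take up methanol, and the E-configured O-aryl oxocarbenium ion 22 remains as a contact ion pair with the phosphate; the benzoate-bearing carbon of 21 then attacks C2, because the 2,4,6-trioxygenated ring A of unit 3 stabilises the resulting benzylic cation 23 far better than the acyloxy group could stabilise the alternative. The closest known reaction is the oxa-Povarov reaction (cationic inverse-demand [4+2] annulation) of aryl oxocarbenium ions with styrenes, which has not been run with enol esters, with a chiral Brønsted acid or with partners of this size. Ring C of unit 2 closes by an intramolecular Friedel–Crafts alkylation in which either of the two equivalent ring-A carbons ortho to O1 attacks the C4 cation, a six-membered closure that is exo with respect to the quinone-methide form of the cation. C2 and C3 are set in the first bond formation by a benzoate-endo, aryl-exo arrangement (2,3-cis), favoured by attraction of the ester carbonyl to the cation and by the bulk of the lower dimer; C4 is set in the closure trans to the C3 benzoate, as the E-alkene and shielding of the cation by the neighbouring benzoate both require. The absolute sense of the three centres should follow from the face of the ion pair left open by the 2,4,6-triisopropylphenyl groups of the phosphate. The step therefore needs regioselectivity in the alkene (secured by the aryl group of unit 3), endo selectivity and facial selectivity (backed by the matched counter-anion), and the minor diastereomers would be removed by chromatography.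

Step 18
Reactants: 24 perbenzylated dibromo tetramer carrying a 3-O-benzoate on unit 2
Product: 25 perbenzylated dibromo tetramer with a free 3-OH on unit 2
Conditions: NaOMe (cat.), MeOH–THF, 40 °C
Reagents that add atoms: none
Why: Base-catalysed transesterification removes the benzoate while benzyl ethers, aryl bromides and the interflavan bonds are inert to methoxide.

Step 19
Reactants: 25 perbenzylated dibromo tetramer with a free 3-OH on unit 2
Product: 26 epicatechin-(4β→6)-epiafzelechin-(4β→8)-epicatechin-(4β→6)-epicatechin (target)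
Conditions: H2 (1 atm), Pd(OH)2 on carbon, Et3N (2.2 equiv), THF–MeOH–H2O, rt
Reagents that add atoms: none
Why: Hydrogenolysis over Pd(OH)2 on carbon should cleave the eighteen benzyl ethers and both aryl C–Br bonds in one operation, with the amine taking up HBr so that the acid-labile interflavan bonds survive.

**Compound list**

1 | (−)-epicatechin | O[C@@H]1Cc2c(O)cc(O)cc2O[C@@H]1c1ccc(O)c(O)c1 | starting material
2 | 5,7,3',4'-tetra-O-benzylepicatechin | O[C@@H]1Cc2c(OCc9ccccc9)cc(OCc9ccccc9)cc2O[C@@H]1c1ccc(OCc9ccccc9)c(OCc9ccccc9)c1 | intermediate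
3 | 8-bromo-5,7,3',4'-tetra-O-benzylepicatechin | O[C@@H]1Cc2c(OCc9ccccc9)cc(OCc9ccccc9)c(Br)c2O[C@@H]1c1ccc(OCc9ccccc9)c(OCc9ccccc9)c1 | intermediate
4 | 8-bromo-3,5,7,3',4'-penta-O-benzylepicatechin | c9ccccc9CO[C@@H]1Cc2c(OCc9ccccc9)cc(OCc9ccccc9)c(Br)c2O[C@@H]1c1ccc(OCc9ccccc9)c(OCc9ccccc9)c1 | intermediate
5 | 8-bromo-3,5,7,3',4'-penta-O-benzyl-4β-(2-ethoxyethoxy)epicatechin | CCOCCO[C@H]1c2c(OCc9ccccc9)cc(OCc9ccccc9)c(Br)c2O[C@H](c2ccc(OCc9ccccc9)c(OCc9ccccc9)c2)[C@@H]1OCc9ccccc9 | intermediate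
6 | phloroglucinol | Oc1cc(O)cc(O)c1 | starting material
7 | 2-(8-bromo-penta-O-benzylepicatechin-4β-yl)benzene-1,3,5-triol | Oc1cc(O)c([C@H]2c3c(OCc9ccccc9)cc(OCc9ccccc9)c(Br)c3O[C@H](c3ccc(OCc9ccccc9)c(OCc9ccccc9)c3)[C@@H]2OCc9ccccc9)c(O)c1 | intermediate
8 | 5-O-triisopropylsilyl ether of 7 (para phenol silylated) | CC(C)[Si](Oc1cc(O)c([C@H]2c3c(OCc9ccccc9)cc(OCc9ccccc9)c(Br)c3O[C@H](c3ccc(OCc9ccccc9)c(OCc9ccccc9)c3)[C@@H]2OCc9ccccc9)c(O)c1)(C(C)C)C(C)C | intermediate
9 | 1,3-di-O-benzyl-5-O-triisopropylsilyl ether of 7 | CC(C)[Si](Oc1cc(OCc9ccccc9)c([C@H]2c3c(OCc9ccccc9)cc(OCc9ccccc9)c(Br)c3O[C@H](c3ccc(OCc9ccccc9)c(OCc9ccccc9)c3)[C@@H]2OCc9ccccc9)c(OCc9ccccc9)c1)(C(C)C)C(C)C | intermediate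
10 | 3,5-bis(benzyloxy)-4-(8-bromo-penta-O-benzylepicatechin-4β-yl)phenol | Oc1cc(OCc9ccccc9)c([C@H]2c3c(OCc9ccccc9)cc(OCc9ccccc9)c(Br)c3O[C@H](c3ccc(OCc9ccccc9)c(OCc9ccccc9)c3)[C@@H]2OCc9ccccc9)c(OCc9ccccc9)c1 | intermediate
11 | 4-benzyloxybenzaldehyde | O=Cc1ccc(OCc2ccccc2)cc1 | starting material
12 | 4-benzyloxybenzaldehyde dimethyl acetal | COC(OC)c1ccc(OCc2ccccc2)cc1 | intermediate
13 | 1-benzyloxy-4-[chloro(methoxy)methyl]benzene | COC(Cl)c1ccc(OCc2ccccc2)cc1 | intermediate
14 | methyl aryl acetal of 4-benzyloxybenzaldehyde with phenol 10 | COC(Oc3cc(OCc9ccccc9)c([C@H]4c5c(OCc9ccccc9)cc(OCc9ccccc9)c(Br)c5O[C@H](c5ccc(OCc9ccccc9)c(OCc9ccccc9)c5)[C@@H]4OCc9ccccc9)c(OCc9ccccc9)c3)c1ccc(OCc9ccccc9)cc1 | intermediate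
15 | (triisopropylsilyl)acetylene | C#C[Si](C(C)C)(C(C)C)C(C)C | starting material
16 | 3,5,7,3',4'-penta-O-benzyl-4β-(2-ethoxyethoxy)-8-[(triisopropylsilyl)ethynyl]epicatechin | CCOCCO[C@H]1c2c(OCc9ccccc9)cc(OCc9ccccc9)c(C#C[Si](C(C)C)(C(C)C)C(C)C)c2O[C@H](c2ccc(OCc9ccccc9)c(OCc9ccccc9)c2)[C@@H]1OCc9ccccc9 | intermediate
17 | perbenzylated lower dimer, 8-[(triisopropylsilyl)ethynyl]epicatechin-(4β→6)-8-bromoepicatechin | CC(C)[Si](C#Cc3c(OCc9ccccc9)cc(OCc9ccccc9)c4c3O[C@H](c3ccc(OCc9ccccc9)c(OCc9ccccc9)c3)[C@H](OCc9ccccc9)[C@H]4c3c(OCc9ccccc9)c(Br)c4c(c3OCc9ccccc9)C[C@@H](OCc9ccccc9)[C@@H](c3ccc(OCc9ccccc9)c(OCc9ccccc9)c3)O4)(C(C)C)C(C)C | intermediate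
18 | perbenzylated lower dimer with 8-ethynyl on unit 3 | C#Cc3c(OCc9ccccc9)cc(OCc9ccccc9)c4c3O[C@H](c3ccc(OCc9ccccc9)c(OCc9ccccc9)c3)[C@H](OCc9ccccc9)[C@H]4c3c(OCc9ccccc9)c(Br)c4c(c3OCc9ccccc9)C[C@@H](OCc9ccccc9)[C@@H](c3ccc(OCc9ccccc9)c(OCc9ccccc9)c3)O4 | intermediate
19 | perbenzylated lower dimer with (E)-2-(pinacolboryl)ethenyl on C8 of unit 3 | CC1(C)OB(OC1(C)C)/C=C/c3c(OCc9ccccc9)cc(OCc9ccccc9)c4c3O[C@H](c3ccc(OCc9ccccc9)c(OCc9ccccc9)c3)[C@H](OCc9ccccc9)[C@H]4c3c(OCc9ccccc9)c(Br)c4c(c3OCc9ccccc9)C[C@@H](OCc9ccccc9)[C@@H](c3ccc(OCc9ccccc9)c(OCc9ccccc9)c3)O4 | intermediate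
20 | potassium (E)-alkenyltrifluoroborate of the lower dimer | [K+].F[B-](F)(F)/C=C/c3c(OCc9ccccc9)cc(OCc9ccccc9)c4c3O[C@H](c3ccc(OCc9ccccc9)c(OCc9ccccc9)c3)[C@H](OCc9ccccc9)[C@H]4c3c(OCc9ccccc9)c(Br)c4c(c3OCc9ccccc9)C[C@@H](OCc9ccccc9)[C@@H](c3ccc(OCc9ccccc9)c(OCc9ccccc9)c3)O4 | intermediate
21 | (E)-enol benzoate on C8 of unit 3 of the perbenzylated lower dimer | O=C(c1ccccc1)O/C=C/c3c(OCc9ccccc9)cc(OCc9ccccc9)c4c3O[C@H](c3ccc(OCc9ccccc9)c(OCc9ccccc9)c3)[C@H](OCc9ccccc9)[C@H]4c3c(OCc9ccccc9)c(Br)c4c(c3OCc9ccccc9)C[C@@H](OCc9ccccc9)[C@@H](c3ccc(OCc9ccccc9)c(OCc9ccccc9)c3)O4 | intermediate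
22 | E-configured O-aryl oxocarbenium ion from 14 (cation shown, paired with the phosphate) | c9ccccc9COc1ccc(cc1)/C=[O+]/c3cc(OCc9ccccc9)c([C@H]4c5c(OCc9ccccc9)cc(OCc9ccccc9)c(Br)c5O[C@H](c5ccc(OCc9ccccc9)c(OCc9ccccc9)c5)[C@@H]4OCc9ccccc9)c(OCc9ccccc9)c3 | intermediate
23 | open-chain benzylic cation after C2–C3 bond formation (cation shown) | c9ccccc9COc1ccc([C@@H](Oc3cc(OCc9ccccc9)c([C@H]4c5c(OCc9ccccc9)cc(OCc9ccccc9)c(Br)c5O[C@H](c5ccc(OCc9ccccc9)c(OCc9ccccc9)c5)[C@@H]4OCc9ccccc9)c(OCc9ccccc9)c3)[C@H](OC(=O)c6ccccc6)[CH+]c3c(OCc9ccccc9)cc(OCc9ccccc9)c4c3O[C@H](c3ccc(OCc9ccccc9)c(OCc9ccccc9)c3)[C@H](OCc9ccccc9)[C@H]4c3c(OCc9ccccc9)c(Br)c4c(c3OCc9ccccc9)C[C@@H](OCc9ccccc9)[C@@H](c3ccc(OCc9ccccc9)c(OCc9ccccc9)c3)O4)cc1 | intermediate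
24 | perbenzylated dibromo tetramer with 3-O-benzoate on unit 2 (bromine on C8 of units 1 and 4) | c9ccccc9COc1ccc([C@H]2Oc3cc(OCc9ccccc9)c([C@H]4c5c(OCc9ccccc9)cc(OCc9ccccc9)c(Br)c5O[C@H](c5ccc(OCc9ccccc9)c(OCc9ccccc9)c5)[C@@H]4OCc9ccccc9)c(OCc9ccccc9)c3[C@H](c3c(OCc9ccccc9)cc(OCc9ccccc9)c4c3O[C@H](c3ccc(OCc9ccccc9)c(OCc9ccccc9)c3)[C@H](OCc9ccccc9)[C@H]4c3c(OCc9ccccc9)c(Br)c4c(c3OCc9ccccc9)C[C@@H](OCc9ccccc9)[C@@H](c3ccc(OCc9ccccc9)c(OCc9ccccc9)c3)O4)[C@H]2OC(=O)c6ccccc6)cc1 | intermediate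
25 | perbenzylated dibromo tetramer with free 3-OH on unit 2 | c9ccccc9COc1ccc([C@H]2Oc3cc(OCc9ccccc9)c([C@H]4c5c(OCc9ccccc9)cc(OCc9ccccc9)c(Br)c5O[C@H](c5ccc(OCc9ccccc9)c(OCc9ccccc9)c5)[C@@H]4OCc9ccccc9)c(OCc9ccccc9)c3[C@H](c3c(OCc9ccccc9)cc(OCc9ccccc9)c4c3O[C@H](c3ccc(OCc9ccccc9)c(OCc9ccccc9)c3)[C@H](OCc9ccccc9)[C@H]4c3c(OCc9ccccc9)c(Br)c4c(c3OCc9ccccc9)C[C@@H](OCc9ccccc9)[C@@H](c3ccc(OCc9ccccc9)c(OCc9ccccc9)c3)O4)[C@H]2O)cc1 | intermediate
26 | epicatechin-(4β→6)-epiafzelechin-(4β→8)-epicatechin-(4β→6)-epicatechin, CNP0103636.1 | Oc1ccc([C@H]2Oc3cc(O)c([C@H]4c5c(O)cc(O)cc5O[C@H](c5ccc(O)c(O)c5)[C@@H]4O)c(O)c3[C@H](c3c(O)cc(O)c4c3O[C@H](c3ccc(O)c(O)c3)[C@H](O)[C@H]4c3c(O)cc4c(c3O)C[C@@H](O)[C@@H](c3ccc(O)c(O)c3)O4)[C@H]2O)cc1 | target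

**Step count and risks**

Total steps: 19. Longest linear sequence: 12 steps (steps 1–4, 12–16 and 17–19; the upper-half branch through steps 5–8 and 11 is equally long).

Steps most likely to fail:

1. Step 17. The enol ester may be attacked on the wrong face or through the exo arrangement, which would give a mixture of diastereomers at C2–C4 of unit 2. The acetal may also ionise by loss of the phenol instead of methanol, which would divert material into open-chain adducts.
Fallback (known chemistry, from 2, 4 and 5, returning at 26): unit 2 is taken from purchased (−)-epiafzelechin and the chain is assembled by Lewis-acid flavanylation with bromine caps and two orthogonal C4 leaving groups. (−)-Epiafzelechin is benzylated at its three phenols (BnBr, K2CO3) to 5,7,4'-tri-O-benzylepiafzelechin F1, NBS then gives 8-bromo-5,7,4'-tri-O-benzylepiafzelechin F2, and NaH with BnBr gives 8-bromo-3,5,7,4'-tetra-O-benzylepiafzelechin F3. DDQ and 2-ethoxyethanol give 8-bromo-3,5,7,4'-tetra-O-benzyl-4β-(2-ethoxyethoxy)epiafzelechin F4, and 2,6-dimethylbenzenethiol with BF3·OEt2 exchanges the ether to give 8-bromo-3,5,7,4'-tetra-O-benzyl-4β-(2,6-dimethylphenylthio)epiafzelechin F5. Compound 5 is activated by BF3·OEt2, which leaves the thioether alone, and is captured by C6 of F5 (C8 is blocked) to give the perbenzylated dibromo upper dimer with a 4β-arylthio group on unit 2 F6. Compound 2 is benzylated at O3 to 3,5,7,3',4'-penta-O-benzylepicatechin F7 and oxidised with DDQ and 2-ethoxyethanol to 3,5,7,3',4'-penta-O-benzyl-4β-(2-ethoxyethoxy)epicatechin F8. F8 with an excess of 4 and TMSOTf gives the perbenzylated lower dimer with free C8 on unit 3 and bromine on C8 of unit 4 F9. Soft activation of the thioether of F6 (I2, Ag2O) in the presence of F9 joins C4 of unit 2 to C8 of unit 3 and gives the perbenzylated tribromo tetramer F10. Hydrogenolysis of F10 under the conditions of step 19 gives 26.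

2. Step 13. Capture of the C4 cation by the hindered, bromine-deactivated C6 of 4 is slow, so the cation from 16 may instead alkylate the silylalkyne of a second molecule or lose a proton to the flav-3-ene.
Fallback (from 5 and 4, returning at 17): the interflavan bond is made first with a halogen-capped cation and the alkyne is introduced afterwards. Bromine–lithium exchange on 5 (n-BuLi, THF, −78 °C) and quenching with I2 give 3,5,7,3',4'-penta-O-benzyl-4β-(2-ethoxyethoxy)-8-iodoepicatechin F11. F11 and 4 (3 equiv) under TMSOTf give the perbenzylated lower dimer with iodine on C8 of unit 3 and bromine on C8 of unit 4 F12. A Sonogashira coupling of F12 with 15 at room temperature (PdCl2(PPh3)2, CuI, Et3N), which should occur at the iodide only, returns to 17.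

3. Step 16. The electron-rich, doubly ortho-substituted styrenyl trifluoroborate may undergo protodeboronation or oxidative homocoupling faster than C–O coupling.
Fallback (from 18, returning at 21): the enol ester is made from the aldehyde oxidation level. Anti-Markovnikov hydroboration of 18 with dicyclohexylborane and oxidation with NaBO3 give the perbenzylated lower dimer with a 2-oxoethyl group on C8 of unit 3 F13. Its potassium enolate (KN(SiMe3)2, THF, −78 °C) is O-acylated with benzoic anhydride. The flanking ortho oxygens should favour the E-enol benzoate, which is separated from any Z-isomer to give 21.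

**Further compounds**

F1 | step 17 | 5,7,4'-tri-O-benzylepiafzelechin | c9ccccc9COc1ccc([C@H]2Oc3cc(OCc9ccccc9)cc(OCc9ccccc9)c3C[C@H]2O)cc1
F2 | step 17 | 8-bromo-5,7,4'-tri-O-benzylepiafzelechin | c9ccccc9COc1ccc([C@H]2Oc3c(Br)c(OCc9ccccc9)cc(OCc9ccccc9)c3C[C@H]2O)cc1
F3 | step 17 | 8-bromo-3,5,7,4'-tetra-O-benzylepiafzelechin | c9ccccc9COc1ccc([C@H]2Oc3c(Br)c(OCc9ccccc9)cc(OCc9ccccc9)c3C[C@H]2OCc9ccccc9)cc1
F4 | step 17 | 8-bromo-3,5,7,4'-tetra-O-benzyl-4β-(2-ethoxyethoxy)epiafzelechin | c9ccccc9COc1ccc([C@H]2Oc3c(Br)c(OCc9ccccc9)cc(OCc9ccccc9)c3[C@H](OCCOCC)[C@H]2OCc9ccccc9)cc1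
F5 | step 17 | 8-bromo-3,5,7,4'-tetra-O-benzyl-4β-(2,6-dimethylphenylthio)epiafzelechin | c9ccccc9COc1ccc([C@H]2Oc3c(Br)c(OCc9ccccc9)cc(OCc9ccccc9)c3[C@H](Sc3c(C)cccc3C)[C@H]2OCc9ccccc9)cc1
F6 | step 17 | perbenzylated dibromo upper dimer, 8-bromoepicatechin-(4β→6)-8-bromo-4β-(2,6-dimethylphenylthio)epiafzelechin | c9ccccc9COc1ccc([C@H]2Oc3c(Br)c(OCc9ccccc9)c([C@H]4c5c(OCc9ccccc9)cc(OCc9ccccc9)c(Br)c5O[C@H](c5ccc(OCc9ccccc9)c(OCc9ccccc9)c5)[C@@H]4OCc9ccccc9)c(OCc9ccccc9)c3[C@H](Sc3c(C)cccc3C)[C@H]2OCc9ccccc9)cc1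
F7 | step 17 | 3,5,7,3',4'-penta-O-benzylepicatechin | c9ccccc9CO[C@@H]1Cc2c(OCc9ccccc9)cc(OCc9ccccc9)cc2O[C@@H]1c1ccc(OCc9ccccc9)c(OCc9ccccc9)c1
F8 | step 17 | 3,5,7,3',4'-penta-O-benzyl-4β-(2-ethoxyethoxy)epicatechin | CCOCCO[C@H]1c2c(OCc9ccccc9)cc(OCc9ccccc9)cc2O[C@H](c2ccc(OCc9ccccc9)c(OCc9ccccc9)c2)[C@@H]1OCc9ccccc9
F9 | step 17 | perbenzylated lower dimer, epicatechin-(4β→6)-8-bromoepicatechin with free C8 on unit 3 | c3c(OCc9ccccc9)cc(OCc9ccccc9)c4c3O[C@H](c3ccc(OCc9ccccc9)c(OCc9ccccc9)c3)[C@H](OCc9ccccc9)[C@H]4c3c(OCc9ccccc9)c(Br)c4c(c3OCc9ccccc9)C[C@@H](OCc9ccccc9)[C@@H](c3ccc(OCc9ccccc9)c(OCc9ccccc9)c3)O4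
F10 | step 17 | perbenzylated tribromo tetramer (bromine on C8 of units 1, 2 and 4, 3-O-benzyl on unit 2) | c9ccccc9COc1ccc([C@H]2Oc3c(Br)c(OCc9ccccc9)c([C@H]4c5c(OCc9ccccc9)cc(OCc9ccccc9)c(Br)c5O[C@H](c5ccc(OCc9ccccc9)c(OCc9ccccc9)c5)[C@@H]4OCc9ccccc9)c(OCc9ccccc9)c3[C@H](c3c(OCc9ccccc9)cc(OCc9ccccc9)c4c3O[C@H](c3ccc(OCc9ccccc9)c(OCc9ccccc9)c3)[C@H](OCc9ccccc9)[C@H]4c3c(OCc9ccccc9)c(Br)c4c(c3OCc9ccccc9)C[C@@H](OCc9ccccc9)[C@@H](c3ccc(OCc9ccccc9)c(OCc9ccccc9)c3)O4)[C@H]2OCc9ccccc9)cc1
F11 | step 13 | 3,5,7,3',4'-penta-O-benzyl-4β-(2-ethoxyethoxy)-8-iodoepicatechin | CCOCCO[C@H]1c2c(OCc9ccccc9)cc(OCc9ccccc9)c(I)c2O[C@H](c2ccc(OCc9ccccc9)c(OCc9ccccc9)c2)[C@@H]1OCc9ccccc9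
F12 | step 13 | perbenzylated lower dimer, 8-iodoepicatechin-(4β→6)-8-bromoepicatechin | Ic3c(OCc9ccccc9)cc(OCc9ccccc9)c4c3O[C@H](c3ccc(OCc9ccccc9)c(OCc9ccccc9)c3)[C@H](OCc9ccccc9)[C@H]4c3c(OCc9ccccc9)c(Br)c4c(c3OCc9ccccc9)C[C@@H](OCc9ccccc9)[C@@H](c3ccc(OCc9ccccc9)c(OCc9ccccc9)c3)O4
F13 | step 16 | perbenzylated lower dimer with a 2-oxoethyl group on C8 of unit 3 | O=CCc3c(OCc9ccccc9)cc(OCc9ccccc9)c4c3O[C@H](c3ccc(OCc9ccccc9)c(OCc9ccccc9)c3)[C@H](OCc9ccccc9)[C@H]4c3c(OCc9ccccc9)c(Br)c4c(c3OCc9ccccc9)C[C@@H](OCc9ccccc9)[C@@H](c3ccc(OCc9ccccc9)c(OCc9ccccc9)c3)O4
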